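**Retrosynthetic overview**

1. Labels: Cs is the spiro carbon, Ca the tetrahydropyran carbon bearing ring C, Cb the one bearing the heptamethylene chain. Ring A is attached last by Suzuki coupling to a lactim triflate; ring B and Cs are built on a lactone carbonyl from a 3-methoxyacrylate unit and ammonia.
2. Structural feature: ring C is a 2,5-disubstituted pyrrole (C2 on Ca, C5 on the chain). Without its nitrogen, the four pyrrole carbons, Ca, Cb and the seven CH2 groups form a 13-membered carbocycle trans-fused to the tetrahydropyran, and those four carbons can be carried as a conjugated diyne.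
3. Ring C comes from the cyclic 1,3-diyne and ammonia (copper-catalysed double hydroamination). The diyne ring is closed by oxidative coupling of an ethynyl group on Ca with a non-8-ynyl chain on Cb, at the future C3–C4 bond of ring C, while Cs is a methyl acetal.
4. The bis-alkyne comes from (S)-parasorbic acid: anti conjugate addition of the C9 alkynyl chain (sets Cb), formaldehyde aldol trapping (sets Ca), lactone to methyl acetal, CH2OH to C≡CH.
5. Ring order: tetrahydropyran (chiral pool) → 13-membered carbocycle → pyrrole ring C → spiro ring B → ring A appended.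

Key step: step 7

Assumption: the lactols and methyl acetals of this route form as mixtures of anomers. They are drawn as one anomer (methoxy trans to the Ca substituent) and used as the mixture, because this carbon later becomes the lactone carbonyl.

**Route**

Step 1
Reactants: 1 trimethylsilylacetylene; 2 1,7-dibromoheptane
Product: 4 (9-bromonon-1-yn-1-yl)trimethylsilane, via lithium acetylide 3 (not isolated)
Conditions: n-BuLi, THF, −78 °C; then 2 (3 equiv), DMPU, −78 °C → rt
Reagents that add atoms: none
Why: SN2 alkylation of a lithium acetylide with a primary bromide, the excess of dibromide keeping the second bromide unreacted.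

Step 2
Reactants: 4 (9-bromonon-1-yn-1-yl)trimethylsilane; 5 (S)-parasorbic acid
Product: 8 (3S,4S,6S)-3-(hydroxymethyl)-6-methyl-4-[9-(trimethylsilyl)non-8-yn-1-yl]oxan-2-one, via Grignard reagent 6 (not isolated), via magnesium enolate 7 (not isolated)
Conditions: Mg, THF, rt; then CuBr·SMe2 (15 mol %), 5, THF, −40 °C; then CH2O (gas), −40 °C; aq. NH4Cl
Reagents that add atoms: formaldehyde, C=O
Why: Copper-catalysed conjugate addition of the Grignard reagent should occur anti to the C6 methyl group (axial attack on the half-chair with pseudo-equatorial methyl), setting Cb trans to the methyl, and the magnesium enolate then adds to formaldehyde on the face away from the new Cb chain (tandem conjugate addition–aldol), setting Ca trans to Cb.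

Step 3
Reactants: 8 hydroxymethyl lactone
Product: 9 (3S,4S,6S)-3-(hydroxymethyl)-6-methyl-4-[9-(trimethylsilyl)non-8-yn-1-yl]oxan-2-ol (lactol; both anomers)
Conditions: i-Bu2AlH (2.3 equiv), CH2Cl2, −78 °C; aq. potassium sodium tartrate
Reagents that add atoms: none
Why: Partial reduction of a δ-lactone by i-Bu2AlH stops at the aluminium lactolate at −78 °C, the first equivalent being consumed by the free hydroxyl, and the silyl alkyne is inert at this temperature.

Step 4
Reactants: 9 lactol
Product: 10 [(2R,3S,4S,6S)-2-methoxy-6-methyl-4-[9-(trimethylsilyl)non-8-yn-1-yl]oxan-3-yl]methanol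
Conditions: MeOH, PPTS (10 mol %), rt
Reagents that add atoms: methanol, CO
Why: Acid-catalysed Fischer-type acetalisation through the ring oxocarbenium ion in methanol; the primary alcohol cannot close onto this carbon (it would give an oxetane) and the C-silyl alkyne tolerates mild acid.

Step 5
Reactants: 10 acetal alcohol
Product: 11 (2R,3S,4S,6S)-2-methoxy-6-methyl-4-[9-(trimethylsilyl)non-8-yn-1-yl]oxane-3-carbaldehyde
Conditions: Dess–Martin periodinane, pyridine, CH2Cl2, 0 °C → rt; used crude
Reagents that add atoms: none
Why: Dess–Martin oxidation under buffered, near-neutral conditions gives the aldehyde without enolisation, which matters because the aldehyde is β to the acetal leaving group and α to the Ca stereocentre.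

Step 6
Reactants: 11 aldehyde
Product: 13 (2R,3S,4S,6S)-3-ethynyl-2-methoxy-6-methyl-4-(non-8-yn-1-yl)oxane, via silyl bis-alkyne 12 (not isolated)
Conditions: Me3SiCHN2, n-BuLi, THF, −78 °C; then 11, −78 → 0 °C; then K2CO3 (cat.), MeOH, rt
Reagents that add atoms: trimethylsilyldiazomethane, C[Si](C)(C)C=[N+]=[N-]
Why: Colvin rearrangement: lithiated trimethylsilyldiazomethane adds to the aldehyde at −78 °C faster than it can enolise it (so neither epimerisation at Ca nor β-elimination of methoxide should occur), loss of Me3SiOLi and N2 gives an alkylidene carbene whose 1,2-hydrogen shift gives the alkyne, and methanolysis then removes the alkynyl silyl group.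

Step 7
Reactants: 13 bis-terminal alkyne
Product: 14 cyclic diyne: methyl acetal of the tetrahydropyran trans-fused through Ca–Cb to a cyclotrideca-1,3-diyne (Ca–C≡C–C≡C–(CH2)7–Cb)
Conditions: Cu(OAc)2 (6 equiv), pyridine/Et2O 3:1, 40 °C, syringe-pump addition of 13 over 12 h (final 1 mM)
Reagents that add atoms: none
Why: Each terminal alkyne is deprotonated in pyridine to a copper acetylide, and oxidation by divalent copper joins the two acetylide carbons in a dinuclear copper intermediate (Glaser–Eglinton coupling); the closest known case is the high-dilution Eglinton closure of α,ω-diynes to cycloalka-1,3-diynes. The ring closes end to end as a 13-membered carbocycle in which both reacting sp carbons become ring atoms, the eight-bond path Ca–Cb–(CH2)7 spanning the roughly 6.7 Å between the two propargylic carbons with moderate bending of the diyne rod. No stereocentre is formed, and Ca is not at risk because, with Cs as an acetal, it is not α to a carbonyl and cannot enolise or isomerise to an allene in pyridine. The selectivity needed is ring closure over dimerisation; slow addition keeps the substrate near 1 mM, and the trans vicinal arms sit gauche and convergent in the chair that has both of them equatorial (the diaxial chair cannot reach). The bending strain stored here should help the two nitrogen additions of step 8.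

Step 8
Reactants: 14 cyclic diyne
Product: 15 pyrrolophane methyl acetal: ring C (1H-pyrrole) with C2 on Ca and C5 joined through (CH2)7 to Cb
Conditions: NH3 (excess), CuCl (20 mol %), 1,4-dioxane, sealed vessel, 110 °C
Reagents that add atoms: ammonia, N
Why: Copper-catalysed double hydroamination of a 1,3-diyne (Reisch–Schulte pyrrole synthesis): ammonia adds to one outer alkyne carbon and the enamine closes 5-endo-dig onto the other outer carbon, both additions releasing the bending strain of the ring, with no stereocentre involved and the acetal stable to base.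

Step 9
Reactants: 15 pyrrolophane acetal
Product: 16 pyrrolophane lactol (both anomers)
Conditions: AcOH/THF/H2O 3:1:1, 45 °C
Reagents that add atoms: water, O
Why: Acid-catalysed acetal hydrolysis through the ring oxocarbenium ion, under aqueous acetic acid mild enough for a 2,5-dialkylpyrrole, which cannot trap the cation intramolecularly (only four-membered rings would result).

Step 10
Reactants: 16 lactol
Product: 17 pyrrolophane δ-lactone (Cs as lactone carbonyl, ring C on Ca)
Conditions: (n-Pr4N)RuO4 (5 mol %), NMO, 4 Å MS, CH2Cl2, rt
Reagents that add atoms: none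
Why: Ley–Griffith oxidation of a lactol to the lactone under neutral conditions, which should leave the pyrrole and the now enolisable Ca untouched.

Step 11
Reactants: 17 lactone; 18 methyl (E)-3-methoxyacrylate
Product: 21 spiro tetronate: 4-methoxyfuran-2(5H)-one whose C5 is Cs of the tetrahydropyran, via N-lithio lactone 19 (not isolated), via lithioacrylate 20 (not isolated)
Conditions: 18, LiN(i-Pr)2, THF, −95 °C; 17, LiN(SiMe3)2 (1.0 equiv), THF, −78 °C; combine at −95 °C, warm to 0 °C; aq. NH4Cl
Reagents that add atoms: none
Why: β-Lithiation of the methoxyacrylate (lithium held cis to the ester) gives a vinyllithium that adds to the lactone carbonyl, the pyrrolide anion disfavouring enolisation at Ca, and the lactolate closes onto the cis ester to the butenolide (organolithium addition to a lactone followed by tetronate formation); the spiro configuration formed here is reset in step 12.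

Step 12
Reactants: 21 spiro tetronate
Product: 23 spiro lactam: 4-methoxy-1,5-dihydro-2H-pyrrol-2-one spiro at C5 (= Cs) to the tetrahydropyran with N cis to ring C, via hydroxylactam 22 (not isolated)
Conditions: NH3 (7 M in MeOH), 0 °C → rt; evaporate; CSA (10 mol %), 4 Å MS, CH2Cl2, rt
Reagents that add atoms: ammonia, N
Why: Ammonia opens the activated acylal lactone at its carbonyl to a Z-keto amide that closes to the hydroxylactam, and acid then forms the N-acyliminium ion, which the C6 hydroxyl traps 6-exo under reversible conditions; the spiro centre should settle with the C–N bond axial on the tetrahydropyran (anomeric effect) in the chair that keeps both ansa arms equatorial, which places N cis to ring C as in the target.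

Step 13
Reactants: 23 spiro lactam
Product: 24 lactim triflate: 3-methoxy-5-(trifluoromethylsulfonyloxy)-2H-pyrrole spiro at C2 (= Cs)
Conditions: Tf2O, 2,6-di-tert-butyl-4-methylpyridine, CH2Cl2, −78 → −20 °C; used directly
Reagents that add atoms: triflic anhydride, O=S(=O)(C(F)(F)F)OS(=O)(=O)C(F)(F)F
Why: O-Sulfonylation of the vinylogous-carbamate lactam oxygen, the most nucleophilic site, gives the imidoyl triflate (the activation used for 4-methoxypyrrolin-2-ones in prodiginine chemistry), and the hindered base captures triflic acid so that the N,O-ketal and ring C are not exposed to acid.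

Step 14
Reactants: 24 lactim triflate; 25 N-Boc-pyrrol-2-ylboronic acid
Product: 27 premarineosin A, via N-Boc-premarineosin A 26 (not isolated)
Conditions: Pd(PPh3)4 (10 mol %), aq. K2CO3, 1,4-dioxane, 80 °C; then NaOMe (cat.), MeOH, rt
Reagents that add atoms: none
Why: Suzuki–Miyaura coupling of the imidoyl triflate with the 2-pyrrolylboronic acid forms the ring A–ring B bond without touching Cs, and methoxide then removes the carbamate from the pyrrole nitrogen by transesterification.

**Compound list**

1 | trimethylsilylacetylene | C#C[Si](C)(C)C | starting material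
2 | 1,7-dibromoheptane | BrCCCCCCCBr | starting material
3 | lithium (trimethylsilyl)acetylide | [Li]C#C[Si](C)(C)C | intermediate
4 | (9-bromonon-1-yn-1-yl)trimethylsilane | C[Si](C)(C)C#CCCCCCCCBr | intermediate
5 | (S)-parasorbic acid, (6S)-6-methyl-5,6-dihydro-2H-pyran-2-one | C[C@H]1CC=CC(=O)O1 | starting material
6 | [9-(trimethylsilyl)non-8-yn-1-yl]magnesium bromide | C[Si](C)(C)C#CCCCCCCC[Mg]Br | intermediate
7 | bromomagnesium enolate of the 4,6-trans conjugate adduct | Br[Mg]OC1=C[C@@H](CCCCCCCC#C[Si](C)(C)C)C[C@H](C)O1 | intermediate
8 | (3S,4S,6S)-3-(hydroxymethyl)-6-methyl-4-[9-(trimethylsilyl)non-8-yn-1-yl]oxan-2-one (3,4-trans, 4,6-trans) | O=C1O[C@@H](C)C[C@H](CCCCCCCC#C[Si](C)(C)C)[C@H]1CO | intermediate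
9 | (3S,4S,6S)-3-(hydroxymethyl)-6-methyl-4-[9-(trimethylsilyl)non-8-yn-1-yl]oxan-2-ol, anomeric mixture | OC1O[C@@H](C)C[C@H](CCCCCCCC#C[Si](C)(C)C)[C@H]1CO | intermediate
10 | [(2R,3S,4S,6S)-2-methoxy-6-methyl-4-[9-(trimethylsilyl)non-8-yn-1-yl]oxan-3-yl]methanol | CO[C@@H]1O[C@@H](C)C[C@H](CCCCCCCC#C[Si](C)(C)C)[C@H]1CO | intermediate
11 | (2R,3S,4S,6S)-2-methoxy-6-methyl-4-[9-(trimethylsilyl)non-8-yn-1-yl]oxane-3-carbaldehyde | CO[C@@H]1O[C@@H](C)C[C@H](CCCCCCCC#C[Si](C)(C)C)[C@H]1C=O | intermediate
12 | (2R,3S,4S,6S)-3-ethynyl-2-methoxy-6-methyl-4-[9-(trimethylsilyl)non-8-yn-1-yl]oxane | CO[C@@H]1O[C@@H](C)C[C@H](CCCCCCCC#C[Si](C)(C)C)[C@H]1C#C | intermediate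
13 | (2R,3S,4S,6S)-3-ethynyl-2-methoxy-6-methyl-4-(non-8-yn-1-yl)oxane (key-step precursor) | CO[C@@H]1O[C@@H](C)C[C@H](CCCCCCCC#C)[C@H]1C#C | intermediate
14 | tetrahydropyran methyl acetal trans-fused through Ca–Cb to a cyclotrideca-1,3-diyne (key-step product) | CO[C@@H]2O[C@@H](C)C[C@@H]1CCCCCCCC#CC#C[C@H]12 | intermediate
15 | pyrrolophane methyl acetal: 1H-pyrrole ring C with C2 on Ca and C5 linked by (CH2)7 to Cb | CO[C@@H]2O[C@@H](C)C[C@@H]1CCCCCCCc3ccc([nH]3)[C@H]12 | intermediate
16 | pyrrolophane lactol, anomeric mixture | OC2O[C@@H](C)C[C@@H]1CCCCCCCc3ccc([nH]3)[C@H]12 | intermediate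
17 | pyrrolophane δ-lactone | O=C2O[C@@H](C)C[C@@H]1CCCCCCCc3ccc([nH]3)[C@H]12 | intermediate
18 | methyl (E)-3-methoxyacrylate | CO/C=C/C(=O)OC | starting material
19 | N-lithio derivative of lactone 17 | O=C2O[C@@H](C)C[C@@H]1CCCCCCCc3ccc(n3[Li])[C@H]12 | intermediate
20 | methyl 3-lithio-3-methoxyacrylate, lithium cis to the ester | [Li]/C(OC)=C\C(=O)OC | intermediate
21 | spiro tetronate: 4-methoxyfuran-2(5H)-one spiro at C5 to Cs (spiro epimers) | COC1=CC(=O)OC12O[C@@H](C)C[C@@H]1CCCCCCCc3ccc([nH]3)[C@H]12 | intermediate
22 | hydroxylactam: 5-hydroxy-4-methoxy-1,5-dihydro-2H-pyrrol-2-one carrying at C5 the ring-opened chain (Ca with ring C, Cb, CH2CH(OH)CH3) | COC1=CC(=O)NC1(O)[C@@H]2c3ccc([nH]3)CCCCCCC[C@H]2C[C@H](C)O | intermediate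
23 | spiro lactam: 4-methoxy-1,5-dihydro-2H-pyrrol-2-one spiro at C5 (= Cs), N cis to ring C | COC1=CC(=O)N[C@]12O[C@@H](C)C[C@@H]1CCCCCCCc3ccc([nH]3)[C@H]12 | intermediate
24 | lactim triflate of 23 | COC1=CC(OS(=O)(=O)C(F)(F)F)=N[C@]12O[C@@H](C)C[C@@H]1CCCCCCCc3ccc([nH]3)[C@H]12 | intermediate
25 | N-Boc-pyrrol-2-ylboronic acid | CC(C)(C)OC(=O)n1cccc1B(O)O | starting material
26 | N-Boc-premarineosin A (Boc on ring A nitrogen) | COC1=CC(c2cccn2C(=O)OC(C)(C)C)=N[C@]12O[C@@H](C)C[C@@H]1CCCCCCCc3ccc([nH]3)[C@H]12 | intermediate
27 | premarineosin A | COC1=CC(c2ccc[nH]2)=N[C@]12O[C@@H](C)C[C@@H]1CCCCCCCc3ccc([nH]3)[C@H]12 | target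

**Totals and risks**

Total step count: 14. Longest linear sequence: 14 steps (from 1 and 2 to 27).

Steps most likely to fail:

1. Step 7. Intermolecular coupling to the cyclic dimer and oligomers may outrun closure of the strained 13-membered diyne, whose tether must be almost fully extended. The fallback joins the same two carbons at the sp3 level and sets out from 13. Gold-catalysed Markovnikov hydration of both alkynes ((Ph3P)AuNTf2, MeOH/H2O) should give the bis(methyl ketone) F1. Kinetic double enolisation at the methyl groups (LiN(i-Pr)2, −78 °C) and capture with i-Pr2SiCl2 under dilution would give the cyclic diisopropylsilylene bis-enol ether F2. Oxidative coupling of the silyl bis-enol ether ((NH4)2Ce(NO3)6, NaHCO3, MeCN, −10 °C) would form the 13-membered 1,4-diketone F3, free of diyne strain. Paal–Knorr condensation with NH4OAc in MeOH returns to the route at 15, replacing steps 7 and 8.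

2. Step 12. Ammonia may add to the methoxy-bearing alkene carbon (addition–elimination) instead of opening the acylal carbonyl, or the spiro centre may equilibrate toward the wrong epimer or toward an enamide by loss of the Ca proton. The spiro preference rests on a conformational argument that is not secured by precedent. The fallback delivers nitrogen to Cs first, under kinetic control, and sets out from 21. TMSOTf with TMSN3 (MeCN, −40 °C) ionises the acylal to the ring oxocarbenium ion, and azide adding axially would give the azido acid F4. Staudinger reduction (PMe3, THF/H2O) and carbodiimide closure of the amine onto the cis carboxyl return to the route at 23, where acid equilibration remains available.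

3. Step 13. Triflic anhydride may sulfonylate the electron-rich ring C, or the activated lactam may open the N,O-ketal before O-triflation is complete. The fallback activates the lactam through sulfur and sets out from 23. Lawesson's reagent should give the thiolactam F5, and MeI with K2CO3 the S-methyl thioimidate F6. Liebeskind–Srogl coupling with 25 (Pd2(dba)3 as zerovalent palladium source, tri(2-furyl)phosphine, copper thiophene-2-carboxylate CuO2CC4H3S with monovalent copper, THF, 50 °C) returns to the route at 26.

**Further compounds**

F1 | step 7 | bis(methyl ketone): acetyl on Ca and 8-oxononyl on Cb of the methyl acetal, configuration as in 13 | CO[C@@H]1O[C@@H](C)C[C@H](CCCCCCCC(C)=O)[C@H]1C(C)=O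
F2 | step 7 | cyclic diisopropylsilylene bis-enol ether of F1 | CO[C@@H]1O[C@@H](C)C[C@@H]2CCCCCCCC(=C)O[Si](C(C)C)(C(C)C)OC(=C)[C@H]21
F3 | step 7 | 13-membered 1,4-diketone trans-fused to the tetrahydropyran methyl acetal | CO[C@@H]1O[C@@H](C)C[C@@H]2CCCCCCCC(=O)CCC(=O)[C@H]21
F4 | step 12 | azido acid: Cs bearing azide, ring oxygen and the (E)-2-carboxy-1-methoxyvinyl group | CO/C(=C/C(=O)O)[C@]1(N=[N+]=[N-])O[C@@H](C)C[C@@H]2CCCCCCCc3ccc([nH]3)[C@H]21
F5 | step 13 | spiro thiolactam (C=S in place of the lactam C=O of 23) | COC1=CC(=S)N[C@]12O[C@@H](C)C[C@@H]1CCCCCCCc3ccc([nH]3)[C@H]12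
F6 | step 13 | S-methyl thioimidate: 3-methoxy-5-(methylthio)-2H-pyrrole spiro at C2 | COC1=CC(SC)=N[C@]12O[C@@H](C)C[C@@H]1CCCCCCCc3ccc([nH]3)[C@H]12
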